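**Retrosynthetic overview**

1. Last cut: the CH2–CH2 bond C16–C17 (locants of the tetracosa-1,23-diene chain), between the bis-epoxy C24 alcohol 34 (as its triflate) and the C12 homoallylic Grignard reagent 37. The corresponding bond C8–C9 on the other side is cut the same way two steps earlier.
2. Enabling feature: C16 is the exocyclic CH2 on the quaternary carbon C15 of the C14–C15 oxirane (a 2,3-epoxy-1-ol unit). The ring forbids a radical or carbanion at C16 (oxiranylcarbinyl opening, β-elimination) but activates C16–OTf for SN2, and its own carbons are hindered; so C16 is the electrophile and C17 carries the metal.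
3. Core C9–C16: the C2-symmetric bis-epoxy diol 28, from succinaldehyde by double Wittig, DIBAL and a two-fold Sharpless epoxidation. Both oxiranes (four stereocentres, one tartrate) are formed together in step 14, before any chain is attached; no ring is formed later.
4. Both C12 chains come from one repeating C6 unit, 2,3-dimethylbut-3-en-1-ol (Evans deconjugative methylation; the (S)-unit three times, the (R)-unit once). Its bromide serves as Grignard nucleophile and, after ene chlorination, as 2-substituted allyl chloride electrophile; Cu catalysis joins two units.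
5. All eight stereocentres are in place before the key step, which gives the target without protecting groups.

Key step: step 18

Remark: read from the structure, the configuration is 3R,7R,10S,11S,14S,15S,18R,22S, so the two C12 chains are diastereomers (outer C-methyl centre R on one side, S on the other) and the (R)-series of the repeating unit is needed once; both antipodes of 4-benzyl-2-oxazolidinone are taken as commercial.

**Route**

Step 1
Reactants: 1 (4S)-4-benzyl-1,3-oxazolidin-2-one; 2 3-methylbut-2-enoyl chloride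
Product: 4 (4S)-4-benzyl-3-(3-methylbut-2-enoyl)-1,3-oxazolidin-2-one, via N-lithio oxazolidinone 3 (not isolated)
Conditions: n-BuLi (1.0 equiv), THF, −78 °C; then 2, −78 → 0 °C
Reagents that add atoms: none
Why: N-acylation of the lithiated Evans oxazolidinone by the acid chloride (standard imide formation); no stereocentre is formed.

Step 2
Reactants: 4 (4S)-4-benzyl-3-(3-methylbut-2-enoyl)-1,3-oxazolidin-2-one
Product: 6 (4S)-4-benzyl-3-[(2S)-2,3-dimethylbut-3-enoyl]-1,3-oxazolidin-2-one, via sodium dienolate 5 (not isolated)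
Conditions: NaHMDS (1.05 equiv), THF, −78 °C; MeI (excess), −78 → −40 °C
Reagents that add atoms: iodomethane, CI
Why: Evans asymmetric alkylation in its deconjugative form: γ-deprotonation of the s-cis enoyl imide gives the chelated (Z)-dienolate, which is methylated at the α-carbon on the face opposite the benzyl group, setting the (S) C-methyl centre and leaving the isopropenyl double bond.

Step 3
Reactants: 6 (4S)-4-benzyl-3-[(2S)-2,3-dimethylbut-3-enoyl]-1,3-oxazolidin-2-one
Product: 7 (2S)-2,3-dimethylbut-3-en-1-ol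
Conditions: LiBH4, MeOH (1 equiv), Et2O, 0 °C; aq. NaOH work-up; careful distillation (volatile alcohol)
Reagents that add atoms: none
Why: Reductive removal of the Evans auxiliary with LiBH4 reduces only the exocyclic carbonyl, should leave the α-stereocentre untouched and returns the auxiliary.

Step 4
Reactants: 7 (2S)-2,3-dimethylbut-3-en-1-ol
Product: 8 (3S)-4-bromo-2,3-dimethylbut-1-ene
Conditions: PPh3, NBS, CH2Cl2, −20 → 0 °C
Reagents that add atoms: N-bromosuccinimide, O=C1CCC(=O)N1Br
Why: Appel-type bromination proceeds by SN2 at the primary carbinol carbon under neutral conditions, so the neighbouring stereocentre and the acid-sensitive 1,1-disubstituted alkene should survive.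

Step 5
Reactants: 8 (3S)-4-bromo-2,3-dimethylbut-1-ene
Product: 9 (3S)-4-bromo-2-(chloromethyl)-3-methylbut-1-ene
Conditions: Ca(OCl)2, solid CO2, CH2Cl2–H2O, 0 °C
Reagents that add atoms: calcium hypochlorite, [Ca+2].[O-]Cl.[O-]Cl
Why: Ene-type allylic chlorination with hypochlorous acid: Cl+ adds to the terminal CH2 and a proton is lost from the vinylic methyl group (as with the isopropenyl groups of carvone-type substrates), giving the 2-substituted allyl chloride with the stereocentre retained.

Step 6
Reactants: 10 (4R)-4-benzyl-1,3-oxazolidin-2-one; 2 3-methylbut-2-enoyl chloride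
Product: 12 (4R)-4-benzyl-3-(3-methylbut-2-enoyl)-1,3-oxazolidin-2-one, via N-lithio oxazolidinone 11 (not isolated)
Conditions: n-BuLi (1.0 equiv), THF, −78 °C; then 2, −78 → 0 °C
Reagents that add atoms: none
Why: Same N-acylation as step 1 in the enantiomeric series.

Step 7
Reactants: 12 (4R)-4-benzyl-3-(3-methylbut-2-enoyl)-1,3-oxazolidin-2-one
Product: 14 (4R)-4-benzyl-3-[(2R)-2,3-dimethylbut-3-enoyl]-1,3-oxazolidin-2-one, via sodium dienolate 13 (not isolated)
Conditions: NaHMDS (1.05 equiv), THF, −78 °C; MeI (excess), −78 → −40 °C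
Reagents that add atoms: iodomethane, CI
Why: Deconjugative Evans methylation as in step 2; the (R)-auxiliary shields the opposite face and sets the (R) C-methyl centre.

Step 8
Reactants: 14 (4R)-4-benzyl-3-[(2R)-2,3-dimethylbut-3-enoyl]-1,3-oxazolidin-2-one
Product: 15 (2R)-2,3-dimethylbut-3-en-1-ol
Conditions: LiBH4, MeOH (1 equiv), Et2O, 0 °C; aq. NaOH work-up; careful distillation
Reagents that add atoms: none
Why: Reductive auxiliary cleavage as in step 3.

Step 9
Reactants: 15 (2R)-2,3-dimethylbut-3-en-1-ol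
Product: 16 (3R)-4-bromo-2,3-dimethylbut-1-ene
Conditions: PPh3, NBS, CH2Cl2, −20 → 0 °C
Reagents that add atoms: N-bromosuccinimide, O=C1CCC(=O)N1Br
Why: Appel-type SN2 bromination as in step 4.

Step 10
Reactants: 8 (3S)-4-bromo-2,3-dimethylbut-1-ene; 9 (3S)-4-bromo-2-(chloromethyl)-3-methylbut-1-ene
Product: 18 (2S,6R)-1-bromo-2,6,7-trimethyl-3-methylideneoct-7-ene, via Grignard reagent 17 (not isolated)
Conditions: 8, Mg turnings, THF, rt (decanted from excess Mg); added slowly to 9 (1.1 equiv), Li2CuCl4 (3 mol%), THF, −78 → −30 °C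
Reagents that add atoms: none
Why: Copper-catalysed Grignard–allyl chloride coupling (Kochi type): SN2 and SN2′ attack give the same product because both allyl termini are CH2, the hindered primary bromide should be inert at low temperature, and both stereocentres are carried in unchanged.

Step 11
Reactants: 16 (3R)-4-bromo-2,3-dimethylbut-1-ene; 9 (3S)-4-bromo-2-(chloromethyl)-3-methylbut-1-ene
Product: 20 (2S,6S)-1-bromo-2,6,7-trimethyl-3-methylideneoct-7-ene, via Grignard reagent 19 (not isolated)
Conditions: 16, Mg turnings, THF, rt (decanted); added slowly to 9 (1.1 equiv), Li2CuCl4 (3 mol%), THF, −78 → −30 °C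
Reagents that add atoms: none
Why: Same copper-catalysed Grignard–allyl chloride coupling as step 10, here with the (R)-unit as nucleophile, which gives the diastereomeric chain.

Step 12
Reactants: 21 2,5-dimethoxytetrahydrofuran; 22 ethyl 2-(triphenyl-λ5-phosphanylidene)propanoate
Product: 25 diethyl (2E,6E)-2,7-dimethylocta-2,6-dienedioate, via butanedial 23 (not isolated), via enoate aldehyde 24 (not isolated)
Conditions: 0.5 M aq. HCl, 70 °C; NaHCO3 to pH 7; then 22 (2.3 equiv), CH2Cl2–H2O, rt
Reagents that add atoms: none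
Why: Hydrolysis of the cyclic bis-acetal releases succinaldehyde, and Wittig olefination with the stabilised α-methyl ylide should give the (E)-trisubstituted enoate at both ends.

Step 13
Reactants: 25 diethyl (2E,6E)-2,7-dimethylocta-2,6-dienedioate
Product: 26 (2E,6E)-2,7-dimethylocta-2,6-diene-1,8-diol
Conditions: DIBAL-H (4.4 equiv), CH2Cl2, −78 → 0 °C; Rochelle salt work-up
Reagents that add atoms: none
Why: DIBAL-H 1,2-reduction of the two enoates to allylic alcohols keeps the (E)-geometry.

Step 14
Reactants: 26 (2E,6E)-2,7-dimethylocta-2,6-diene-1,8-diol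
Product: 28 [(2S,3S)-3-{2-[(2S,3S)-3-(hydroxymethyl)-3-methyloxiran-2-yl]ethyl}-2-methyloxiran-2-yl]methanol, via mono-epoxide 27 (not isolated)
Conditions: Ti(OiPr)4 (20 mol%), L-(+)-diisopropyl tartrate (26 mol%), anhydrous TBHP (excess), 4 Å MS, CH2Cl2, −20 °C; non-aqueous work-up (Me2S, filtration) because the product is water-soluble
Reagents that add atoms: tert-butyl hydroperoxide, CC(C)(C)OO
Why: Two-fold Sharpless asymmetric epoxidation: with L-(+)-tartrate each (E)-2-methyl allylic alcohol is epoxidised on the face that gives the (2S,3S)-epoxy alcohol (Sharpless mnemonic), so one catalyst sets all four oxirane centres, and material epoxidised with the wrong sense at one end becomes a separable diastereomer.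

Step 15
Reactants: 28 [(2S,3S)-3-{2-[(2S,3S)-3-(hydroxymethyl)-3-methyloxiran-2-yl]ethyl}-2-methyloxiran-2-yl]methanol
Product: 29 [(2S,3S)-3-{2-[(2S,3S)-3-({[tert-butyl(dimethyl)silyl]oxy}methyl)-3-methyloxiran-2-yl]ethyl}-2-methyloxiran-2-yl]methanol
Conditions: TBSCl (1.0 equiv), imidazole, CH2Cl2–DMF, 0 °C; diol and bis-silyl ether recycled
Reagents that add atoms: tert-butyldimethylsilyl chloride, CC(C)(C)[Si](C)(C)Cl
Why: Statistical monosilylation of a C2-symmetric diol; the two hydroxyls are homotopic, so either one gives the same mono-ether.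

Step 16
Reactants: 29 [(2S,3S)-3-{2-[(2S,3S)-3-({[tert-butyl(dimethyl)silyl]oxy}methyl)-3-methyloxiran-2-yl]ethyl}-2-methyloxiran-2-yl]methanol; 18 (2S,6R)-1-bromo-2,6,7-trimethyl-3-methylideneoct-7-ene
Product: 33 tert-butyl(dimethyl){[(2S,3S)-2-methyl-3-(2-{(2S,3S)-3-methyl-3-[(3R,7R)-3,7,8-trimethyl-4-methylidenenon-8-en-1-yl]oxiran-2-yl}ethyl)oxiran-2-yl]methoxy}silane, via lithium alkoxide 30 (not isolated), via epoxy triflate 31 (not isolated), via Grignard reagent 32 (not isolated)
Conditions: 29, n-BuLi (1.0 equiv), Et2O, −78 °C; Tf2O (1.0 equiv), −78 °C; then 32 (from 18, Mg turnings, Et2O, rt, decanted; 1.3 equiv), CuBr·SMe2 (10 mol%), −78 → −40 °C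
Reagents that add atoms: none
Why: In-situ triflation followed by Kotsuki-type copper-catalysed Grignard–triflate coupling: SN2 at the primary carbon next to the oxirane should outrun attack on either trisubstituted oxirane or on the silyl ether, and no stereocentre is involved.

Step 17
Reactants: 33 tert-butyl(dimethyl){[(2S,3S)-2-methyl-3-(2-{(2S,3S)-3-methyl-3-[(3R,7R)-3,7,8-trimethyl-4-methylidenenon-8-en-1-yl]oxiran-2-yl}ethyl)oxiran-2-yl]methoxy}silane
Product: 34 [(2S,3S)-2-methyl-3-(2-{(2S,3S)-3-methyl-3-[(3R,7R)-3,7,8-trimethyl-4-methylidenenon-8-en-1-yl]oxiran-2-yl}ethyl)oxiran-2-yl]methanol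
Conditions: TBAF, THF, 0 °C
Reagents that add atoms: none
Why: Fluoride cleavage of the primary TBS ether; oxiranes and alkenes are inert to TBAF at 0 °C.

Step 18
Reactants: 34 [(2S,3S)-2-methyl-3-(2-{(2S,3S)-3-methyl-3-[(3R,7R)-3,7,8-trimethyl-4-methylidenenon-8-en-1-yl]oxiran-2-yl}ethyl)oxiran-2-yl]methanol; 20 (2S,6S)-1-bromo-2,6,7-trimethyl-3-methylideneoct-7-ene
Product: 38 (3R,7R,10S,11S,14S,15S,18R,22S)-10,11:14,15-diepoxy-2,3,7,10,15,18,22,23-octamethyl-6,19-dimethylidenetetracosa-1,23-diene, via lithium alkoxide 35 (not isolated), via epoxy triflate 36 (not isolated), via Grignard reagent 37 (not isolated)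
Conditions: 34, n-BuLi (1.0 equiv), Et2O, −78 °C; Tf2O (1.0 equiv), −78 °C; then 37 (from 20, Mg turnings, Et2O, rt, decanted; 1.5 equiv), CuBr·SMe2 (10 mol%), −78 → −40 °C; cold NH4Cl quench
Reagents that add atoms: none
Why: O-Triflation of the lithium alkoxide gives the 2,3-epoxy-1-triflate 36, and the organocopper species formed from 37 and catalytic CuBr displaces the triflate at the primary carbon by SN2 (oxidative addition to a dialkylcopper(III), then reductive elimination), a Kotsuki-type Cu-catalysed Grignard–triflate coupling as used for epoxy triflates of Sharpless origin. No ring is closed and no stereocentre is created: the six stereocentres of 34 and the two of 37 are carried through because the new bond joins two CH2 carbons. The step needs chemoselectivity for C–OTf over the two oxiranes and over the four 1,1-disubstituted alkenes; this should be secured by the leaving-group gap between triflate and an oxirane oxygen, by the quaternary and secondary ring carbons of each trisubstituted oxirane, and by the low temperature. The oxirane on the neighbouring quaternary carbon also fixes the polarity: a carbanion or radical at that CH2 would open the ring, so this carbon is the electrophile and the chain carries the magnesium. The homoallylic Grignard reagent should keep its configuration because its stereocentre is β to the metal and the cyclopropylcarbinyl rearrangement is slow below room temperature.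

**Compound list**

1 | (4S)-4-benzyl-1,3-oxazolidin-2-one | O=C1N[C@@H](Cc2ccccc2)CO1 | starting material
2 | 3-methylbut-2-enoyl chloride | CC(C)=CC(Cl)=O | starting material
3 | N-lithio-(4S)-4-benzyl-1,3-oxazolidin-2-one | [Li]N1[C@@H](Cc2ccccc2)COC1=O | intermediate
4 | (4S)-4-benzyl-3-(3-methylbut-2-enoyl)-1,3-oxazolidin-2-one | CC(C)=CC(=O)N1[C@@H](Cc2ccccc2)COC1=O | intermediate
5 | sodium (Z)-dienolate of 4 | [Na]O/C(=C\C(C)=C)N1[C@@H](Cc2ccccc2)COC1=O | intermediate
6 | (4S)-4-benzyl-3-[(2S)-2,3-dimethylbut-3-enoyl]-1,3-oxazolidin-2-one | C=C(C)[C@H](C)C(=O)N1[C@@H](Cc2ccccc2)COC1=O | intermediate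
7 | (2S)-2,3-dimethylbut-3-en-1-ol | OC[C@@H](C)C(C)=C | intermediate
8 | (3S)-4-bromo-2,3-dimethylbut-1-ene | BrC[C@@H](C)C(C)=C | intermediate
9 | (3S)-4-bromo-2-(chloromethyl)-3-methylbut-1-ene | BrC[C@@H](C)C(=C)CCl | intermediate
10 | (4R)-4-benzyl-1,3-oxazolidin-2-one | O=C1N[C@H](Cc2ccccc2)CO1 | starting material
11 | N-lithio-(4R)-4-benzyl-1,3-oxazolidin-2-one | [Li]N1[C@H](Cc2ccccc2)COC1=O | intermediate
12 | (4R)-4-benzyl-3-(3-methylbut-2-enoyl)-1,3-oxazolidin-2-one | CC(C)=CC(=O)N1[C@H](Cc2ccccc2)COC1=O | intermediate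
13 | sodium (Z)-dienolate of 12 | [Na]O/C(=C\C(C)=C)N1[C@H](Cc2ccccc2)COC1=O | intermediate
14 | (4R)-4-benzyl-3-[(2R)-2,3-dimethylbut-3-enoyl]-1,3-oxazolidin-2-one | C=C(C)[C@@H](C)C(=O)N1[C@H](Cc2ccccc2)COC1=O | intermediate
15 | (2R)-2,3-dimethylbut-3-en-1-ol | OC[C@H](C)C(C)=C | intermediate
16 | (3R)-4-bromo-2,3-dimethylbut-1-ene | BrC[C@H](C)C(C)=C | intermediate
17 | [(2S)-2,3-dimethylbut-3-en-1-yl]magnesium bromide | Br[Mg]C[C@@H](C)C(C)=C | intermediate
18 | (2S,6R)-1-bromo-2,6,7-trimethyl-3-methylideneoct-7-ene | C=C(C)[C@H](C)CCC(=C)[C@H](C)CBr | intermediate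
19 | [(2R)-2,3-dimethylbut-3-en-1-yl]magnesium bromide | Br[Mg]C[C@H](C)C(C)=C | intermediate
20 | (2S,6S)-1-bromo-2,6,7-trimethyl-3-methylideneoct-7-ene | BrC[C@@H](C)C(=C)CC[C@H](C)C(C)=C | intermediate
21 | 2,5-dimethoxytetrahydrofuran (cis/trans mixture) | COC1CCC(OC)O1 | starting material
22 | ethyl 2-(triphenyl-λ5-phosphanylidene)propanoate | CCOC(=O)C(C)=P(c1ccccc1)(c1ccccc1)c1ccccc1 | starting material
23 | butanedial (succinaldehyde) | O=CCCC=O | intermediate
24 | ethyl (2E)-2-methyl-6-oxohex-2-enoate | CCOC(=O)/C(C)=C/CCC=O | intermediate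
25 | diethyl (2E,6E)-2,7-dimethylocta-2,6-dienedioate | CCOC(=O)/C(C)=C/CC/C=C(C)/C(=O)OCC | intermediate
26 | (2E,6E)-2,7-dimethylocta-2,6-diene-1,8-diol | OC/C(C)=C/CC/C=C(C)/CO | intermediate
27 | (2E)-5-[(2S,3S)-3-(hydroxymethyl)-3-methyloxiran-2-yl]-2-methylpent-2-en-1-ol | OC[C@]1(C)O[C@H]1CC/C=C(C)/CO | intermediate
28 | [(2S,3S)-3-{2-[(2S,3S)-3-(hydroxymethyl)-3-methyloxiran-2-yl]ethyl}-2-methyloxiran-2-yl]methanol | OC[C@]1(C)O[C@H]1CC[C@@H]1O[C@@]1(C)CO | intermediate
29 | [(2S,3S)-3-{2-[(2S,3S)-3-({[tert-butyl(dimethyl)silyl]oxy}methyl)-3-methyloxiran-2-yl]ethyl}-2-methyloxiran-2-yl]methanol | OC[C@]1(C)O[C@H]1CC[C@@H]1O[C@@]1(C)CO[Si](C)(C)C(C)(C)C | intermediate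
30 | lithium alkoxide of 29 | [Li]OC[C@]1(C)O[C@H]1CC[C@@H]1O[C@@]1(C)CO[Si](C)(C)C(C)(C)C | intermediate
31 | trifluoromethanesulfonate of 29 | O=S(=O)(OC[C@]1(C)O[C@H]1CC[C@@H]1O[C@@]1(C)CO[Si](C)(C)C(C)(C)C)C(F)(F)F | intermediate
32 | [(2S,6R)-2,6,7-trimethyl-3-methylideneoct-7-en-1-yl]magnesium bromide | C=C(C)[C@H](C)CCC(=C)[C@H](C)C[Mg]Br | intermediate
33 | tert-butyl(dimethyl){[(2S,3S)-2-methyl-3-(2-{(2S,3S)-3-methyl-3-[(3R,7R)-3,7,8-trimethyl-4-methylidenenon-8-en-1-yl]oxiran-2-yl}ethyl)oxiran-2-yl]methoxy}silane | C=C(C)[C@H](C)CCC(=C)[C@H](C)CC[C@]1(C)O[C@H]1CC[C@@H]1O[C@@]1(C)CO[Si](C)(C)C(C)(C)C | intermediate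
34 | [(2S,3S)-2-methyl-3-(2-{(2S,3S)-3-methyl-3-[(3R,7R)-3,7,8-trimethyl-4-methylidenenon-8-en-1-yl]oxiran-2-yl}ethyl)oxiran-2-yl]methanol | C=C(C)[C@H](C)CCC(=C)[C@H](C)CC[C@]1(C)O[C@H]1CC[C@@H]1O[C@@]1(C)CO | intermediate
35 | lithium alkoxide of 34 | C=C(C)[C@H](C)CCC(=C)[C@H](C)CC[C@]1(C)O[C@H]1CC[C@@H]1O[C@@]1(C)CO[Li] | intermediate
36 | trifluoromethanesulfonate of 34 | C=C(C)[C@H](C)CCC(=C)[C@H](C)CC[C@]1(C)O[C@H]1CC[C@@H]1O[C@@]1(C)COS(=O)(=O)C(F)(F)F | intermediate
37 | [(2S,6S)-2,6,7-trimethyl-3-methylideneoct-7-en-1-yl]magnesium bromide | Br[Mg]C[C@@H](C)C(=C)CC[C@H](C)C(C)=C | intermediate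
38 | (3R,7R,10S,11S,14S,15S,18R,22S)-10,11:14,15-diepoxy-2,3,7,10,15,18,22,23-octamethyl-6,19-dimethylidenetetracosa-1,23-diene | C=C(C)[C@H](C)CCC(=C)[C@H](C)CC[C@]1(C)O[C@H]1CC[C@@H]1O[C@@]1(C)CC[C@@H](C)C(=C)CC[C@H](C)C(=C)C | target

**Summary**

Total step count: 18. Longest linear sequence: 9 steps (1, 2, 3, 4, 5, 10, 16, 17, 18).

Steps most likely to fail:

1. Step 18. Magnesium salts or the organocopper species may open or rearrange the trisubstituted oxiranes faster than the triflate is displaced at its hindered, neopentyl-type carbon, or the epoxy triflate may decompose before it couples. Fallback (sets out from 20 and from 36, made from 34 as in the route; comes back at 38): 20 is treated with sodium benzenesulfinate (DMF, 60 °C) to give {[(2S,6S)-2,6,7-trimethyl-3-methylideneoct-7-en-1-yl]sulfonyl}benzene F1. Deprotonation (n-BuLi, THF–DMPU, −78 °C) gives the α-lithio sulfone F2, which is alkylated at −78 °C by triflate 36 to give the coupled sulfone F3 (both epimers at the sulfonyl carbon). Reductive desulfonylation (Na/Hg, Na2HPO4, MeOH–THF, −20 °C) should then give 38. The stabilised carbanion is less Lewis acidic and a softer nucleophile than the Grignard reagent; the low temperature and the buffered amalgam are meant to prevent the γ,δ-epoxy sulfone anion from closing onto the oxirane.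

2. Step 5. The ene chlorination may abstract the methine hydrogen at the stereocentre instead of a methyl hydrogen (shifting the double bond into the tetrasubstituted position and erasing the stereocentre), or may chlorinate twice. Fallback (sets out from 8, comes back at 9): catalytic SeO2 with TBHP (CH2Cl2, rt) oxidises the vinylic methyl group (ene reaction then [2,3]-shift; methyl is preferred over methine in 1,1-disubstituted alkenes) to (3S)-4-bromo-3-methyl-2-methylidenebutan-1-ol F4. PPh3/NCS (CH2Cl2, 0 °C) then converts the allylic alcohol into 9; direct and allylic displacement give the same chloride.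

3. Step 15. Statistical silylation cannot favour the mono-ether, and the polar bis-epoxy diol may be lost through poor recovery from water, silyl migration or base-induced oxirane isomerisation during repeated recycling. Fallback (sets out from 26, uses 32, comes back at 34): the desymmetrisation is moved to the diene stage and the oxiranes are introduced one at a time on lipophilic material. 26 (used in excess and recovered) is monosilylated (TBSCl, imidazole, DMF) to (2E,6E)-8-{[tert-butyl(dimethyl)silyl]oxy}-2,7-dimethylocta-2,6-dien-1-ol F5. Sharpless epoxidation of the free allylic alcohol (L-(+)-DIPT) gives the mono-epoxy alcohol F6. Triflation (Tf2O, 2,6-lutidine, CH2Cl2, −78 °C) gives the epoxy triflate F7, and coupling with 32 (CuBr·SMe2, Et2O, −78 → −40 °C) gives the silyl ether F8. TBAF releases the allylic alcohol F9, and a second Sharpless epoxidation (L-(+)-DIPT), to which the isolated 1,1-disubstituted alkenes are inert, should give 34.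

**Further compounds**

F1 | step 18 | {[(2S,6S)-2,6,7-trimethyl-3-methylideneoct-7-en-1-yl]sulfonyl}benzene | O=S(=O)(C[C@@H](C)C(=C)CC[C@H](C)C(C)=C)c1ccccc1
F2 | step 18 | α-lithio derivative of F1 | [Li]C([C@@H](C)C(=C)CC[C@H](C)C(C)=C)S(=O)(=O)c1ccccc1
F3 | step 18 | coupled sulfone: 38 bearing a phenylsulfonyl group on the chain CH2 next to the C-methyl centre (C17), both epimers | C=C(C)[C@H](C)CCC(=C)[C@H](C)CC[C@]1(C)O[C@H]1CC[C@@H]1O[C@@]1(C)CC([C@@H](C)C(=C)CC[C@H](C)C(C)=C)S(=O)(=O)c1ccccc1
F4 | step 5 | (3S)-4-bromo-3-methyl-2-methylidenebutan-1-ol | OCC(=C)[C@H](C)CBr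
F5 | step 15 | (2E,6E)-8-{[tert-butyl(dimethyl)silyl]oxy}-2,7-dimethylocta-2,6-dien-1-ol | OC/C(C)=C/CC/C=C(C)/CO[Si](C)(C)C(C)(C)C
F6 | step 15 | [(2S,3S)-3-[(3E)-5-{[tert-butyl(dimethyl)silyl]oxy}-4-methylpent-3-en-1-yl]-2-methyloxiran-2-yl]methanol | OC[C@]1(C)O[C@H]1CC/C=C(C)/CO[Si](C)(C)C(C)(C)C
F7 | step 15 | trifluoromethanesulfonate of F6 | O=S(=O)(OC[C@]1(C)O[C@H]1CC/C=C(C)/CO[Si](C)(C)C(C)(C)C)C(F)(F)F
F8 | step 15 | tert-butyl(dimethyl){[(2E)-2-methyl-5-{(2S,3S)-3-methyl-3-[(3R,7R)-3,7,8-trimethyl-4-methylidenenon-8-en-1-yl]oxiran-2-yl}pent-2-en-1-yl]oxy}silane | C=C(C)[C@H](C)CCC(=C)[C@H](C)CC[C@]1(C)O[C@H]1CC/C=C(C)/CO[Si](C)(C)C(C)(C)C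
F9 | step 15 | (2E)-2-methyl-5-{(2S,3S)-3-methyl-3-[(3R,7R)-3,7,8-trimethyl-4-methylidenenon-8-en-1-yl]oxiran-2-yl}pent-2-en-1-ol | C=C(C)[C@H](C)CCC(=C)[C@H](C)CC[C@]1(C)O[C@H]1CC/C=C(C)/CO
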